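**Plan**

1. Retrosynthesis: the C3–Br bond is cut first, back to a C3–CO2H group (ipso-bromodecarboxylation). The pyrrole ring is then cut at N1–C2 (condensation) and at C3–C3a ([3,3] shift across an N–O bond). This leaves methyl propiolate and N-(3,5-dibromophenyl)hydroxylamine, which comes from 1,3-dibromo-5-nitrobenzene.
2. Enabling feature: in the benzo ring the three heteroatom-bearing carbons C4 (Br), C6 (Br) and C7a (N) stand 1,3,5 to one another. The N-aryl precursor is therefore C2v-symmetric and its two ortho carbons (future C3a and C7) are equivalent, so the 4-/6-regioisomer problem of meta-substituted N-aryl precursors cannot arise. The bond to C3a, which lies between C7a–N and C4–Br, is made intramolecularly.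
3. The C3–C3a bond joins two carbons that are both nucleophilic in their parent forms (aniline ortho carbon, ester α-carbon). The weak N–O bond of an O-vinylhydroxylamine is the built-in oxidant that allows this union of like polarity.
4. Forward: the benzene ring is bought. The nitro group is reduced to the hydroxylamine, and a one-flask O-vinylation/[3,3] shift/condensation builds the pyrrole ring. The ester that activated the alkyne is saponified and its carboxyl group is exchanged for bromine at C3, so no C–H bromination selectivity (C3 against C2, mono against di) is called upon.
5. Stereochemistry: the target is planar and has no stereocentre, so nothing has to be set.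

Key step: step 2

Remark on the chemistry: the target is achiral, so the request for a single enantiomer places no demand on the route. The task is constitutional control of the three bromines and of the ring fusion. Compounds 1 and 4 are catalogue chemicals.

**Route**

Step 1
Reactants: 1 1,3-dibromo-5-nitrobenzene
Product: 3 N-(3,5-dibromophenyl)hydroxylamine, via nitrosoarene 2 (not isolated)
Conditions: Zn dust (2.2 equiv), NH4Cl (4 equiv), THF/H2O, 0 °C to rt; filtered, extracted, used at once under N2
Reagents that add atoms: none
Why: Zinc in buffered ammonium chloride (the classical partial reduction of nitroarenes) should stop at the four-electron stage, because the two bromines make the N-arylhydroxylamine a poor substrate for further reduction and for Bamberger rearrangement, while aryl C–Br bonds are inert to zinc under these near-neutral conditions.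

Step 2
Reactants: 3 N-(3,5-dibromophenyl)hydroxylamine; 4 methyl propiolate
Product: 7 methyl 4,6-dibromo-1H-indole-3-carboxylate, via N-oxyenamine 5 (not isolated), via aminoaryl formylacetate 6 (not isolated)
Conditions: 4 (1.1 equiv), DABCO (10 mol %), CH2Cl2, −15 °C to rt, N2
Reagents that add atoms: none
Why: DABCO adds to 4 to give a β-ammonium allenolate that deprotonates the hydroxylamine, whose oxygen then adds to the β-carbon and expels DABCO to give N-oxyenamine 5. Compound 5 should undergo a [3,3]-sigmatropic (hetero-Cope) shift that breaks N–O and makes C3–C3a, the dienimine tautomerises to aniline 6, and the NH2 group of 6 condenses with the formyl group to make N1–C2 with loss of water. The closest known reaction type is the DABCO-catalysed annulation of N-arylhydroxylamines with conjugated terminal alkynes to 3-acceptor indoles, a relative of the Fischer and Bartoli indolisations. The pyrrole ring is closed by 5-exo-trig attack of the aniline nitrogen on the aldehyde carbon followed by dehydration, after the C–C bond has been set through a six-membered chair-like pericyclic transition state. No stereocentre remains, since the CH of 6 is enolisable and becomes sp2 in the product. The step needs O- rather than N-addition to the alkyne (secured by the two bromines lowering the nucleophilicity of nitrogen and by the α-effect oxygen under DABCO catalysis) and closure on the aldehyde rather than the ester carbonyl (faster, and ending in an aromatic ring); the site of the C–C bond needs no control because both ortho carbons are equivalent by C2v symmetry, and the concerted intramolecular shift should tolerate the adjacent bromine and the deactivated ring.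

Step 3
Reactants: 7 methyl 4,6-dibromo-1H-indole-3-carboxylate
Product: 9 4,6-dibromo-1H-indole-3-carboxylic acid, via sodium carboxylate 8 (not isolated)
Conditions: NaOH (5 equiv), MeOH/H2O 3:1, 70 °C; then 1 M HCl, 0 °C, to pH 3, filtration
Reagents that add atoms: sodium hydroxide, [Na+].[OH-]
Why: Saponification (BAc2) of the vinylogous-carbamate ester needs heat and excess hydroxide because of donation from the indole nitrogen and shielding by the peri C4–Br, conditions that the aryl bromides tolerate, and cold acidification to pH 3 should precipitate the acid before acid-catalysed protodecarboxylation sets in.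

Step 4
Reactants: 9 4,6-dibromo-1H-indole-3-carboxylic acid
Product: 11 3,4,6-tribromo-1H-indole, via 3-bromoindolenine acid 10 (not isolated)
Conditions: NBS (1.0 equiv), LiOAc (10 mol %), DMF, 0 °C to rt, dark; aq. Na2S2O3/NaHCO3 work-up
Reagents that add atoms: N-bromosuccinimide, O=C1CCC(=O)N1Br
Why: Ipso-bromodecarboxylation (Hunsdiecker-type halodecarboxylation of an electron-rich heteroaromatic acid) should occur because Br+ from NBS attacks C3, the enamine β-carbon and most nucleophilic position, to give bromoindolenine 10, which rearomatises by loss of CO2 from its carboxylate, so bromine enters only where the carboxyl stood and one equivalent of NBS leaves C2 of the deactivated product untouched.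

**Compound list**

1 | 1,3-dibromo-5-nitrobenzene | O=[N+]([O-])c1cc(Br)cc(Br)c1 | starting material
2 | 1,3-dibromo-5-nitrosobenzene (not isolated) | O=Nc1cc(Br)cc(Br)c1 | intermediate
3 | N-(3,5-dibromophenyl)hydroxylamine | ONc1cc(Br)cc(Br)c1 | intermediate
4 | methyl propiolate (methyl prop-2-ynoate) | C#CC(=O)OC | starting material
5 | methyl (E)-3-{[(3,5-dibromophenyl)amino]oxy}prop-2-enoate (N-oxyenamine, not isolated) | COC(=O)/C=C/ONc1cc(Br)cc(Br)c1 | intermediate
6 | methyl 2-(2-amino-4,6-dibromophenyl)-3-oxopropanoate (racemic, enolisable, not isolated) | COC(=O)C(C=O)c1c(N)cc(Br)cc1Br | intermediate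
7 | methyl 4,6-dibromo-1H-indole-3-carboxylate | COC(=O)c1c[nH]c2cc(Br)cc(Br)c12 | intermediate
8 | sodium 4,6-dibromo-1H-indole-3-carboxylate (not isolated) | [Na+].[O-]C(=O)c1c[nH]c2cc(Br)cc(Br)c12 | intermediate
9 | 4,6-dibromo-1H-indole-3-carboxylic acid | OC(=O)c1c[nH]c2cc(Br)cc(Br)c12 | intermediate
10 | 3,4,6-tribromo-3H-indole-3-carboxylic acid (racemic, transient, not isolated) | OC(=O)C1(Br)C=Nc2cc(Br)cc(Br)c12 | intermediate
11 | 3,4,6-tribromo-1H-indole | Brc1cc(Br)c2c(Br)c[nH]c2c1 | target

**Step count and risks**

Total step count: 4. Longest linear sequence: 4 steps (1 → 3 → 7 → 9 → 11).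

Steps most likely to fail, in order of risk:

Step 2. The process at risk is addition of the hydroxylamine through nitrogen instead of oxygen, or base-induced disproportionation of 3 before the sigmatropic shift. The fallback sets out from 1 and returns to the route at 7. It makes the C3–C3a bond by a palladium(II)-catalysed oxidative C–H/C–H cyclisation of an N-aryl enaminoester, which again profits from the equivalence of the two ortho carbons. Compound 1 is reduced fully (Fe, NH4Cl, EtOH/H2O, 80 °C) to 3,5-dibromoaniline F1. F1 is added to methyl propiolate 4 (MeOH, 60 °C) to give methyl (Z)-3-[(3,5-dibromophenyl)amino]prop-2-enoate F2; the hydrogen-bonded Z isomer is expected to prevail and the geometry is mobile under the next conditions. Pd(OAc)2 (10 mol %), Cu(OAc)2 (3 equiv), K2CO3, DMF, 80–120 °C should then palladate the enamine α-carbon, activate an ortho C–H bond and reductively eliminate to 7.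

Step 4. The process at risk is bromination at C2 or at nitrogen, or further bromination of the product, in competition with ipso attack at the hindered, carboxyl-bearing C3. The fallback sets out from 9 and returns to the route at 11. It separates loss of CO2 from bromination: 9 is protodecarboxylated (AcOH, 100 °C, or catalytic Ag2CO3 with AcOH in DMSO, 120 °C) to 4,6-dibromo-1H-indole F3. F3 is then brominated at the free C3 by ordinary electrophilic substitution (NBS 1.0 equiv, DMF, 0 °C) to give 11.

Step 3. The process at risk is stalled hydrolysis of the deactivated, peri-shielded ester (under base the indole is deprotonated and the ester becomes still less electrophilic), or uncontrolled loss of CO2 under forcing conditions. The fallback sets out from 3 and returns to the route at 9. It releases the carboxyl group by acidolysis of a tert-butyl ester instead of by acyl substitution. Step 2 is run on 3 with commercial tert-butyl propiolate (DABCO 10 mol %, CH2Cl2, −15 °C to rt). This should pass through tert-butyl (E)-3-{[(3,5-dibromophenyl)amino]oxy}prop-2-enoate F4 and tert-butyl 2-(2-amino-4,6-dibromophenyl)-3-oxopropanoate F5, neither isolated, to tert-butyl 4,6-dibromo-1H-indole-3-carboxylate F6. TFA/CH2Cl2 at 0 °C then cleaves the tert-butyl–oxygen bond of F6 to give 9.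

**Further compounds**

F1 | step 2 | 3,5-dibromoaniline | Nc1cc(Br)cc(Br)c1
F2 | step 2 | methyl (Z)-3-[(3,5-dibromophenyl)amino]prop-2-enoate | COC(=O)/C=C\Nc1cc(Br)cc(Br)c1
F3 | step 4 | 4,6-dibromo-1H-indole | Brc1cc(Br)c2cc[nH]c2c1
F4 | step 3 | tert-butyl (E)-3-{[(3,5-dibromophenyl)amino]oxy}prop-2-enoate | CC(C)(C)OC(=O)/C=C/ONc1cc(Br)cc(Br)c1
F5 | step 3 | tert-butyl 2-(2-amino-4,6-dibromophenyl)-3-oxopropanoate | CC(C)(C)OC(=O)C(C=O)c1c(N)cc(Br)cc1Br
F6 | step 3 | tert-butyl 4,6-dibromo-1H-indole-3-carboxylate | CC(C)(C)OC(=O)c1c[nH]c2cc(Br)cc(Br)c12
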